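On the cyclohexane ring C5–C10, O6 and C11 are cis (both β) across C6–C7, while O8 is trans to C11 across C7–C8 and cis (α) to O9 across C8–C9. A carbon handed from O6 over a C7=C8 double bond and then pushed off C8 from the rear by the C9 oxygen substituent produces exactly this pattern.
Target 32 ⇐ C15–OH oxidation, desilylation, O9 angeloylation, C13 methylenation ⇐ trans-fused 8,12-lactone 24 ⇐ acyl transfer O6→O8, directed first by an 8,9-acetonide and then by an O6 silyl ether ⇐ cis-fused 6,12-lactone 8,9-carbonate 17.
17 ⇐ invertive opening of C11–C8 by the C9 carbonate, then loss of CO2 ⇐ cyclopropane-fused lactone 14 ⇐ carbene addition (forms C11–C7 and C11–C8) ⇐ C6 diazomalonate 13.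
13 ⇐ 6β-alcohol 10 ⇐ C6 allylic oxidation and 1,2-reduction ⇐ cyclohexene 8 ⇐ Diels–Alder adduct 3 of 1 and 2 (sets C5, C9, C10). The C5 side chain is carried as an electron-poor enol triflate and is later cross-coupled to bring in C15.
Ring order: cyclohexene (step 1); cyclopropane and 6,12-γ-lactone together (step 10); cyclic carbonate as the cyclopropane opens (step 11); acetonide (step 15); 8,12-γ-lactone (step 18).

Key step: step 10

Numbering: ring carbons are C5–C10; C1/C2 is the vinyl group on C10; C4/C3/C15 is the side chain on C5; C11–C13 are the lactone carbons. β is the face of the C10 methyl group and α is the opposite face.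
Assumption: the facial sense of the oxazaborolidinium catalyst in step 1 is assigned from the formyl C–H···O binding model for 2-substituted enals. If stereochemical correlation at alcohol 6 shows the opposite sense, the catalyst made from (R)-diphenylprolinol is used instead.

Step 1
Reactants: 1 (E)-buta-1,3-dien-1-yl acetate (commercial E/Z mixture; only the E isomer cycloadds) + 2 ethyl (E)-3-methyl-4-oxobut-2-enoate
Product: 3 ethyl (1R,5R,6S)-5-acetoxy-6-formyl-6-methylcyclohex-3-ene-1-carboxylate (5β-CO2Et; 9α-OAc; 10α-CHO; 10β-Me)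
Conditions: (S)-3,3-diphenyl-1-(2-methylphenyl)tetrahydro-1H,3H-pyrrolo[1,2-c][1,3,2]oxazaborole (20 mol %), (CF3SO2)2NH (18 mol %), 1 (3 equiv), CH2Cl2, −78 to −40 °C; Et3N quench
Reagents that add atoms: none
Why: Enantioselective Lewis-acid-catalysed Diels–Alder reaction in which boron binds the formyl oxygen, so the aldehyde governs regiochemistry (free diene terminus to the carbon β to CHO, acetoxy-bearing terminus to the methyl-bearing carbon) and endo orientation (OAc cis to CHO at C9/C10), the E-alkene fixes CHO trans to CO2Et (C10/C5), the catalyst leaves open the Re face of the methyl-bearing carbon, and an acyloxy diene cannot pass a silyl group to the triflimide and start an achiral background catalysis.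

Step 2
Reactants: 3 aldehyde ester
Product: 4 ethyl 9α-acetoxy-10β-methyl-10α-vinylcyclohex-7-ene-5β-carboxylate
Conditions: Ph3PCH3Br (1.5 equiv), KOtBu (1.4 equiv), THF, 0 °C; then 3, −78 to 0 °C
Reagents that add atoms: methyltriphenylphosphonium bromide, C[P+](c1ccccc1)(c1ccccc1)c1ccccc1.[Br-]
Why: Wittig methylenation; the non-stabilised ylide attacks the aldehyde far faster than the ester or acetate carbonyl groups, and because C10 is quaternary no stereocentre next to the reacting carbon can epimerise.

Step 3
Reactants: 4 vinyl ester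
Product: 6 hydroxy ketone (5β-acetyl; 9α-OH; 10β-Me; 10α-vinyl; C7=C8), via N-methoxy-N-methylamide 5 (not isolated)
Conditions: MeNH(OMe)·HCl (1.5 equiv), MeMgCl (8 equiv), THF, −15 °C to rt; aq. NH4Cl
Reagents that add atoms: methylmagnesium chloride, C[Mg]Cl; N,O-dimethylhydroxylamine hydrochloride, CNOC.Cl (its atoms stay only in 5)
Why: Acyl substitution through the N-methoxy-N-methylamide; the magnesium amide made in situ converts the ester into 5, whose chelated adduct with MeMgCl persists until work-up and so stops at the ketone without epimerising C5, while excess Grignard reagent removes the acetate from O9.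

Step 4
Reactants: 6 hydroxy ketone
Product: 7 9α-O-methoxycarbonyl derivative of 6 (methyl carbonate)
Conditions: ClCO2Me (3 equiv), pyridine, DMAP (cat.), CH2Cl2, 0 °C to rt
Reagents that add atoms: methyl chloroformate, COC(=O)Cl
Why: Chloroformate acylation of the hindered allylic alcohol under nucleophilic catalysis; a methyl carbonate is chosen because, unlike a tert-butyl carbonate, it cannot fragment to isobutene and CO2 under the Lewis acid of step 11 before it has served as the internal nucleophile.

Step 5
Reactants: 7 carbonate ketone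
Product: 8 enol triflate (5β-[1-(trifluoromethylsulfonyloxy)vinyl]; 9α-OCO2Me; 10β-Me; 10α-vinyl; C7=C8)
Conditions: KHMDS (1.1 equiv), THF, −78 °C; PhNTf2 (1.2 equiv), −78 to 0 °C
Reagents that add atoms: N-phenylbis(trifluoromethanesulfonimide), O=S(=O)(N(c1ccccc1)S(=O)(=O)C(F)(F)F)C(F)(F)F
Why: Kinetic enolisation and O-sulfonylation; the bulky amide base removes a methyl proton rather than the hindered C5–H, and the resulting 1,1-disubstituted enol triflate resists oxidants and electrophilic carbenes yet remains a cross-coupling handle for C15.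

Step 6
Reactants: 8 enol triflate
Product: 9 cyclohex-7-en-6-one (6-oxo derivative of 8)
Conditions: CrO3 (15 equiv), 3,5-dimethylpyrazole (15 equiv), CH2Cl2, −20 °C
Reagents that add atoms: chromium trioxide, O=[Cr](=O)=O
Why: Chromium-mediated allylic oxidation of a ring CH2 to the enone; C6–H2 is the only accessible allylic position, because C9–H is neopentyl and deactivated by the carbonate, the vinyl group has no allylic hydrogen, and the enol triflate is electron-poor.

Step 7
Reactants: 9 enone
Product: 10 6β-allylic alcohol (6β-OH cis to the 5β side chain)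
Conditions: NaBH4, CeCl3·7H2O, MeOH, −78 °C
Reagents that add atoms: none
Why: Luche 1,2-reduction; the β face of the carbonyl group is screened by the C5 side chain and the C10 methyl group, so hydride should arrive from the α face and set C6 with the hydroxyl β, and the cold, buffered medium spares the base-sensitive C5–H.

Step 8
Reactants: 10 6β-allylic alcohol + 11 3-tert-butoxy-3-oxopropanoic acid (mono-tert-butyl malonate)
Product: 12 6β-O-(tert-butyl malonyl) ester of 10
Conditions: 11 (1.5 equiv), DCC, DMAP (cat.), CH2Cl2, 0 °C to rt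
Reagents that add atoms: none
Why: Steglich esterification; the carbodiimide-activated malonic half ester acylates the hindered secondary alcohol with retention at C6.

Step 9
Reactants: 12 mixed malonate
Product: 13 cyclohex-7-en-6β-yl tert-butyl diazomalonate (9α-OCO2Me; 5β-enol triflate; 10β-Me; 10α-vinyl)
Conditions: 4-AcNHC6H4SO2N3 (1.3 equiv), Et3N, MeCN, rt
Reagents that add atoms: 4-acetamidobenzenesulfonyl azide, CC(=O)Nc1ccc(cc1)S(=O)(=O)N=[N+]=[N-]
Why: Regitz diazo transfer to the doubly activated methylene group under mild amine base, which leaves the carbonate, triflate and allylic ester untouched.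

Step 10
Reactants: 13 diazomalonate
Product: 14 tricyclic cyclopropane-fused 6,12-lactone tert-butyl ester (C11 bonded to the β faces of C7 and C8; C12 on the side of C6; ester exo; 9α-OCO2Me; 5β-enol triflate)
Conditions: Rh2(OAc)4 (2 mol %), ClCH2CH2Cl, 80 °C, 13 added by syringe pump over 10 h (final 0.005 M)
Reagents that add atoms: none
Why: Dirhodium tetraacetate binds the diazo carbon of 13, N2 departs, and the electrophilic rhodium carbene adds to C7=C8 in one concerted but asynchronous [2+1] event that forms C11–C7 and C11–C8. The closest known reaction type is the rhodium- or copper-catalysed intramolecular cyclopropanation of allylic diazoacetates and diazomalonates, cyclohex-2-enyl esters included, which gives 3-oxabicyclo[3.1.0]hexan-2-ones. The cyclopropane (C7–C8–C11) closes by the [2+1] addition itself, and the γ-lactone (C11–C12–O6–C6–C7) closes in the same event in the five-membered mode in which the tethered carbon reaches the proximal alkene carbon C7. The three-atom link O6–C12–C11 from the β-oriented, pseudoaxial O6 can span only the β face, so C7 and C8 both receive C11 there (syn addition keeps H7 and H8 cis), and C11 is fixed because C12 has to stay on the same side of the cyclopropane as C6, which leaves the tert-butyl ester exo. The step needs site selectivity among three alkenes as well as face selectivity. These are secured because the C5 enol triflate is too electron-poor for an electrophilic carbene (an isopropenyl group here would be a cis-placed, more nucleophilic homoallylic competitor leading to a δ-lactone), the C10 vinyl group lies on the α face out of reach, and C5–H is anti to O6, which shuts off C–H insertion.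

Step 11
Reactants: 14 tricyclic cyclopropane lactone ester
Product: 17 cis-fused 6β,12-lactone 8α,9α-cyclic carbonate (C11H2; 5β-enol triflate), via dioxolanylium triflate 15 (not isolated), via malonic half acid 16 (not isolated)
Conditions: TMSOTf (3 equiv), 2,6-di-tert-butylpyridine (1.5 equiv), CH2Cl2, −20 °C to rt; aq. NaOAc/AcOH buffer (pH 5), THF, rt; then toluene, 100 °C
Reagents that add atoms: water, O; trimethylsilyl trifluoromethanesulfonate, C[Si](C)(C)OS(=O)(=O)C(F)(F)F (its atoms stay only in 15)
Why: Proposed new method: the silyl triflate first converts the tert-butyl ester into a silyl ester and then silylates a malonyl carbonyl oxygen, which polarises C11–C8, the cyclopropane bond that overlaps best with both carbonyl π systems in the rigid 3-oxabicyclo[3.1.0]hexanone; the carbonyl oxygen of the α-oriented C9 methyl carbonate, held anti to that bond, attacks C8 from the rear in a five-membered exo-tet closure, so C8 is inverted and O8 ends α and cis to O9, giving trioxycarbenium salt 15 with C11 stored as a bis-silyl ketene acetal; buffered water converts 15 into the cyclic carbonate and half acid 16, which loses CO2 on heating; the closest known reaction types are the homoconjugate opening with inversion of 2-oxo-3-oxabicyclo[3.1.0]hexane-1-carboxylates by external nucleophiles, the iodotrimethylsilane opening of acceptor cyclopropanes, and the participation of neighbouring carbonates in Lewis-acid opening of epoxides, but a carbonate has not been shown to open an acceptor-only cyclopropane.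

Step 12
Reactants: 17 lactone carbonate enol triflate
Product: 18 allylic alcohol (5β-[3-hydroxyprop-1-en-2-yl]; 6,12-lactone; 8,9-carbonate)
Conditions: Bu3SnCH2OH (1.5 equiv), Pd(PPh3)4 (10 mol %), LiCl (4 equiv), 1,4-dioxane, 90 °C
Reagents that add atoms: (tributylstannyl)methanol, CCCC[Sn](CCCC)(CCCC)CO
Why: Stille coupling; zerovalent palladium inserts into the vinyl C–OTf bond, chloride assists transmetalation, and tin transfers the hydroxymethyl group, a known hydroxymethylation of enol triflates that brings in C15 already oxygenated and makes a late selenium dioxide oxidation unnecessary.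

Step 13
Reactants: 18 allylic alcohol
Product: 19 15-O-tert-butyldiphenylsilyl ether of 18
Conditions: TBDPSCl (1.2 equiv), imidazole, CH2Cl2, rt
Reagents that add atoms: tert-butyl(chloro)diphenylsilane, CC(C)(C)[Si](Cl)(c1ccccc1)c1ccccc1
Why: Silylation of the only free hydroxyl group; the tert-butyldiphenylsilyl ether is chosen to survive the aqueous acid of step 18.

Step 14
Reactants: 19 silyl ether carbonate
Product: 20 8α,9α-diol 6β,12-lactone
Conditions: K2CO3 (0.3 equiv), MeOH, 0 °C
Reagents that add atoms: none
Why: Base-catalysed transesterification; the five-membered cyclic carbonate is the most electrophilic carbonyl group and is methanolysed to the cis-diol, while any lactone that opens should reclose on work-up to the cis-fused 6,12-lactone.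

Step 15
Reactants: 20 diol lactone
Product: 21 8α,9α-O-isopropylidene 6β,12-lactone
Conditions: Me2C(OMe)2, pyridinium 4-toluenesulfonate (cat.), CH2Cl2, rt
Reagents that add atoms: 2,2-dimethoxypropane, COC(C)(C)OC
Why: Acid-catalysed transketalisation; only the cis-8α,9α-diol can form the five-membered acetonide, which blocks O8 while the lactone is being opened.

Step 16
Reactants: 21 acetonide lactone
Product: 22 6β-hydroxy N-methoxy-N-methylamide (C7β–CH2C(O)N(OMe)Me; 8,9-acetonide)
Conditions: MeNH(OMe)·HCl (5 equiv), AlMe3 (5 equiv), CH2Cl2, 0 °C to rt; aq. potassium sodium tartrate; used crude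
Reagents that add atoms: N,O-dimethylhydroxylamine hydrochloride, CNOC.Cl
Why: Aluminium-amide aminolysis of a lactone; the hydroxy amide does not reclose under the neutral work-up, which frees O6 for protection.

Step 17
Reactants: 22 hydroxy amide
Product: 23 6β-O-tert-butyldimethylsilyl ether of 22
Conditions: TBSOTf (2 equiv), 2,6-lutidine (3 equiv), CH2Cl2, 0 °C to rt
Reagents that add atoms: tert-butyldimethylsilyl trifluoromethanesulfonate, CC(C)(C)[Si](C)(C)OS(=O)(=O)C(F)(F)F
Why: Silyl triflate silylation of a hindered axial alcohol; once O6 is capped, the acyl group can later go only to O8, which overrides the likely thermodynamic preference for the cis-fused lactone.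

Step 18
Reactants: 23 silyl ether amide
Product: 24 trans-fused 8α,12-lactone with free 9α-OH (6β-OTBS; 15-OTBDPS)
Conditions: AcOH–H2O–THF (4:1:1), 55 °C
Reagents that add atoms: none
Why: Acidic acetonide hydrolysis followed by lactonisation; of the two hydroxyl groups released only the equatorial O8–H can reach C12 in a five-membered ring (O9 is 1,3-trans to the C7 side chain), and loss of the weakly basic N,O-dimethylhydroxylamine drives closure of the 8,12-lactone without touching any stereocentre.

Step 19
Reactants: 24 8,12-lactone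
Product: 27 α-methylene 8,12-lactone (C11=C13; 9α-OH free), via Mannich base 25 (not isolated), via methiodide 26 (not isolated)
Conditions: LDA (2.4 equiv), THF, −78 °C; CH2=NMe2+ I− (3 equiv), −78 °C to rt; MeI, MeOH, rt; aq. NaHCO3, CH2Cl2
Reagents that add atoms: dimethyl(methylidene)ammonium iodide, C=[N+](C)C.[I-]; iodomethane, CI (its atoms stay only in 26)
Why: Mannich-type α-methylenation of a lactone; the lithium enolate (with O9 carried as its alkoxide) is aminomethylated, and quaternisation followed by mild base triggers β-elimination to the exocyclic alkene.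

Step 20
Reactants: 27 α-methylene lactone alcohol + 28 angelic acid ((Z)-2-methylbut-2-enoic acid)
Product: 30 9α-O-angelate (6β-OTBS; 15-OTBDPS), via mixed anhydride 29 (not isolated)
Conditions: 28 (4 equiv), 2,4,6-Cl3C6H2COCl (4 equiv), Et3N, toluene, rt; then 27, 80 °C
Reagents that add atoms: 2,4,6-trichlorobenzoyl chloride, O=C(Cl)c1c(Cl)cc(Cl)cc1Cl (its atoms stay only in 29)
Why: Yamaguchi-type mixed-anhydride acylation run without a nucleophilic pyridine catalyst, conditions known to esterify hindered alcohols with angelic acid without Z to E isomerisation.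

Step 21
Reactants: 30 bis-silyl angelate
Product: 31 6β,15-diol
Conditions: HF·pyridine, pyridine, THF, 0 °C to rt
Reagents that add atoms: none
Why: Fluoride cleavage of both silyl ethers under mildly acidic conditions that spare the angelate, the α-methylene lactone and the trans ring fusion.

Step 22
Reactants: 31 diol
Product: 32 target CNP0320538.1
Conditions: MnO2 (activated, excess), CH2Cl2, rt
Reagents that add atoms: none
Why: MnO2 oxidises allylic alcohols selectively, so the primary C15 alcohol becomes the enal while the saturated secondary C6 hydroxyl group is left alone.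

Compound list
1 | (E)-buta-1,3-dien-1-yl acetate | C=C/C=C/OC(C)=O | starting material
2 | ethyl (E)-3-methyl-4-oxobut-2-enoate | CCOC(=O)/C=C(\C)C=O | starting material
3 | ethyl (1R,5R,6S)-5-acetoxy-6-formyl-6-methylcyclohex-3-ene-1-carboxylate | O=C[C@]1(C)[C@H](OC(C)=O)C=CC[C@H]1C(=O)OCC | intermediate
4 | ethyl 9α-acetoxy-10β-methyl-10α-vinylcyclohex-7-ene-5β-carboxylate | C=C[C@]1(C)[C@H](OC(C)=O)C=CC[C@H]1C(=O)OCC | intermediate
5 | 9α-hydroxy N-methoxy-N-methylamide (not isolated) | C=C[C@]1(C)[C@H](O)C=CC[C@H]1C(=O)N(C)OC | intermediate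
6 | 5β-acetyl-10β-methyl-10α-vinylcyclohex-7-en-9α-ol | C=C[C@]1(C)[C@H](O)C=CC[C@H]1C(C)=O | intermediate
7 | 9α-methyl carbonate of 6 | C=C[C@]1(C)[C@H](OC(=O)OC)C=CC[C@H]1C(C)=O | intermediate
8 | 5β-(1-triflyloxyvinyl) 9α-methyl carbonate | C=C[C@]1(C)[C@H](OC(=O)OC)C=CC[C@H]1C(=C)OS(=O)(=O)C(F)(F)F | intermediate
9 | cyclohex-7-en-6-one derived from 8 | C=C[C@]1(C)[C@H](OC(=O)OC)C=CC(=O)[C@H]1C(=C)OS(=O)(=O)C(F)(F)F | intermediate
10 | 6β-allylic alcohol | C=C[C@]1(C)[C@H](OC(=O)OC)C=C[C@@H](O)[C@H]1C(=C)OS(=O)(=O)C(F)(F)F | intermediate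
11 | 3-tert-butoxy-3-oxopropanoic acid | CC(C)(C)OC(=O)CC(=O)O | starting material
12 | 6β-O-(tert-butyl malonyl) ester | C=C[C@]1(C)[C@H](OC(=O)OC)C=C[C@@H](OC(=O)CC(=O)OC(C)(C)C)[C@H]1C(=C)OS(=O)(=O)C(F)(F)F | intermediate
13 | cyclohex-7-en-6β-yl tert-butyl diazomalonate (key-step precursor) | C=C[C@]1(C)[C@H](OC(=O)OC)C=C[C@@H](OC(=O)C(=[N+]=[N-])C(=O)OC(C)(C)C)[C@H]1C(=C)OS(=O)(=O)C(F)(F)F | intermediate
14 | tricyclic cyclopropane-fused 6,12-lactone tert-butyl ester (key-step product) | C=C[C@]1(C)[C@H](OC(=O)OC)[C@H]2[C@@]3(C(=O)OC(C)(C)C)C(=O)O[C@@H]([C@H]1C(=C)OS(=O)(=O)C(F)(F)F)[C@@H]23 | intermediate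
15 | 2-methoxy-1,3-dioxolan-2-ylium triflate with C11 bis-silyl ketene acetal (not isolated) | C=C[C@]1(C)[C@@H]2OC(OC)=[O+][C@@H]2[C@H]3C(=C(O[Si](C)(C)C)O[Si](C)(C)C)C(=O)O[C@H]3[C@H]1C(=C)OS(=O)(=O)C(F)(F)F.[O-]S(=O)(=O)C(F)(F)F | intermediate
16 | 11-carboxy 6,12-lactone 8,9-carbonate, C11 labile (not isolated) | C=C[C@]1(C)[C@@H]2OC(=O)O[C@@H]2[C@H]3C(C(=O)O)C(=O)O[C@H]3[C@H]1C(=C)OS(=O)(=O)C(F)(F)F | intermediate
17 | 6β,12-lactone 8α,9α-cyclic carbonate enol triflate | C=C[C@]1(C)[C@@H]2OC(=O)O[C@@H]2[C@H]3CC(=O)O[C@H]3[C@H]1C(=C)OS(=O)(=O)C(F)(F)F | intermediate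
18 | 15-hydroxy 6,12-lactone 8,9-carbonate | C=C[C@]1(C)[C@@H]2OC(=O)O[C@@H]2[C@H]3CC(=O)O[C@H]3[C@H]1C(=C)CO | intermediate
19 | 15-OTBDPS 6,12-lactone 8,9-carbonate | C=C[C@]1(C)[C@@H]2OC(=O)O[C@@H]2[C@H]3CC(=O)O[C@H]3[C@H]1C(=C)CO[Si](c1ccccc1)(c1ccccc1)C(C)(C)C | intermediate
20 | 8α,9α-diol 6,12-lactone | C=C[C@]1(C)[C@H](O)[C@H](O)[C@H]2CC(=O)O[C@H]2[C@H]1C(=C)CO[Si](c1ccccc1)(c1ccccc1)C(C)(C)C | intermediate
21 | 8,9-acetonide 6,12-lactone | C=C[C@]1(C)[C@@H]2OC(C)(C)O[C@@H]2[C@H]3CC(=O)O[C@H]3[C@H]1C(=C)CO[Si](c1ccccc1)(c1ccccc1)C(C)(C)C | intermediate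
22 | 6β-hydroxy N-methoxy-N-methylamide acetonide | C=C[C@]1(C)[C@@H]2OC(C)(C)O[C@@H]2[C@@H](CC(=O)N(C)OC)[C@@H](O)[C@H]1C(=C)CO[Si](c1ccccc1)(c1ccccc1)C(C)(C)C | intermediate
23 | 6β-OTBS N-methoxy-N-methylamide acetonide | C=C[C@]1(C)[C@@H]2OC(C)(C)O[C@@H]2[C@@H](CC(=O)N(C)OC)[C@@H](O[Si](C)(C)C(C)(C)C)[C@H]1C(=C)CO[Si](c1ccccc1)(c1ccccc1)C(C)(C)C | intermediate
24 | trans-fused 8α,12-lactone, 9α-OH, 6β-OTBS | C=C[C@]1(C)[C@H](O)[C@@H]2OC(=O)C[C@H]2[C@@H](O[Si](C)(C)C(C)(C)C)[C@H]1C(=C)CO[Si](c1ccccc1)(c1ccccc1)C(C)(C)C | intermediate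
25 | 11-(dimethylaminomethyl) lactone (not isolated) | C=C[C@]1(C)[C@H](O)[C@@H]2OC(=O)C(CN(C)C)[C@H]2[C@@H](O[Si](C)(C)C(C)(C)C)[C@H]1C(=C)CO[Si](c1ccccc1)(c1ccccc1)C(C)(C)C | intermediate
26 | trimethylammonium iodide of 25 (not isolated) | C=C[C@]1(C)[C@H](O)[C@@H]2OC(=O)C(C[N+](C)(C)C)[C@H]2[C@@H](O[Si](C)(C)C(C)(C)C)[C@H]1C(=C)CO[Si](c1ccccc1)(c1ccccc1)C(C)(C)C.[I-] | intermediate
27 | α-methylene 8,12-lactone, 9α-OH | C=C[C@]1(C)[C@H](O)[C@@H]2OC(=O)C(=C)[C@H]2[C@@H](O[Si](C)(C)C(C)(C)C)[C@H]1C(=C)CO[Si](c1ccccc1)(c1ccccc1)C(C)(C)C | intermediate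
28 | angelic acid | C/C=C(/C)C(=O)O | starting material
29 | angelic 2,4,6-trichlorobenzoic anhydride (not isolated) | C/C=C(/C)C(=O)OC(=O)c1c(Cl)cc(Cl)cc1Cl | intermediate
30 | 9α-O-angelate, 6β-OTBS, 15-OTBDPS | C=C[C@]1(C)[C@H](OC(=O)/C(C)=C\C)[C@@H]2OC(=O)C(=C)[C@H]2[C@@H](O[Si](C)(C)C(C)(C)C)[C@H]1C(=C)CO[Si](c1ccccc1)(c1ccccc1)C(C)(C)C | intermediate
31 | 9α-O-angelate 6β,15-diol | C=C[C@]1(C)[C@H](OC(=O)/C(C)=C\C)[C@@H]2OC(=O)C(=C)[C@H]2[C@@H](O)[C@H]1C(=C)CO | intermediate
32 | CNP0320538.1 | C=C[C@]1(C)[C@H](OC(=O)/C(C)=C\C)[C@@H]2OC(=O)C(=C)[C@H]2[C@@H](O)[C@H]1C(=C)C=O | target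

Total step count: 22. Longest linear sequence: 22 steps (from 1 and 2; compounds 11 and 28 are bought).

Steps most likely to fail

Step 11. The carbonate carbonyl oxygen may be too weak a nucleophile for a secondary carbon that is inductively deactivated by O9. The silyl Lewis acid would then degrade the substrate, or the opening would lose its regiochemistry, before the internal displacement occurs. The fallback replaces the internal nucleophile by an external one and uses the documented homoconjugate addition of heteroatom nucleophiles to 2-oxo-3-oxabicyclo[3.1.0]hexane-1-carboxylates, which breaks the same exocyclic bond with inversion. It sets out from 14. Caesium acetate in DMSO at 80 °C should give the 8α-acetoxy malonyl lactone F1. CF3CO2H in CH2Cl2, followed by heating in toluene, removes the tert-butyl ester and CO2 to give the 8α-acetoxy 6,12-lactone F2. The conditions of steps 12 and 13 then give the 15-hydroxy acetate F3 and the 15-silyl ether acetate F4. K2CO3 in MeOH removes both the acetate and the methyl carbonate, and the route is rejoined at 20.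

Step 10. Two allylic C–O bonds deactivate C7=C8, so capture of the carbene may be slow, and carbene dimerisation or insertion into adventitious water may win. The fallback forms the same two bonds one after the other by radical and then polar chemistry, without a carbene. It sets out from 12. Deprotonation (NaH, THF, 0 °C) and N-iodosuccinimide give the iodomalonate F5. Iodine-atom-transfer 5-exo cyclisation ((Bu3Sn)2 cat., sunlamp, benzene, 80 °C) forms C11–C7 on the β face and places iodine on the open α face of C8, giving the 8α-iodo malonyl lactone F6. DBU in CH2Cl2 then closes C11–C8 by 3-exo-tet displacement, and the route is rejoined at 14.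

Step 6. Hydrogen abstraction may occur at C9–H, oxygen may be delivered at the C8 end of the allyl system, or the base-sensitive α-keto enol triflate may lose triflate or epimerise at C5 during oxidation and isolation. The fallback avoids the ketone altogether. It sets out from 8. SeO2 (cat.) and tBuOOH in CH2Cl2 hydroxylate C6 directly by the ene and [2,3]-sigmatropic sequence. The β-epimer formed is 10 itself. The 6α-allylic alcohol F7 is esterified with 11 under Mitsunobu conditions (PPh3, DIAD, toluene, 0 °C) with inversion at C6, and the route is rejoined at 12.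

Further compounds
F1 | step 11 | 8α-acetoxy malonyl lactone | C=C[C@]1(C)[C@H](OC(=O)OC)[C@H](OC(C)=O)[C@H]2C(C(=O)OC(C)(C)C)C(=O)O[C@H]2[C@H]1C(=C)OS(=O)(=O)C(F)(F)F
F2 | step 11 | 8α-acetoxy 6,12-lactone | C=C[C@]1(C)[C@H](OC(=O)OC)[C@H](OC(C)=O)[C@H]2CC(=O)O[C@H]2[C@H]1C(=C)OS(=O)(=O)C(F)(F)F
F3 | step 11 | 15-hydroxy acetate | C=C[C@]1(C)[C@H](OC(=O)OC)[C@H](OC(C)=O)[C@H]2CC(=O)O[C@H]2[C@H]1C(=C)CO
F4 | step 11 | 15-silyl ether acetate | C=C[C@]1(C)[C@H](OC(=O)OC)[C@H](OC(C)=O)[C@H]2CC(=O)O[C@H]2[C@H]1C(=C)CO[Si](c1ccccc1)(c1ccccc1)C(C)(C)C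
F5 | step 10 | iodomalonate | C=C[C@]1(C)[C@H](OC(=O)OC)C=C[C@@H](OC(=O)C(I)C(=O)OC(C)(C)C)[C@H]1C(=C)OS(=O)(=O)C(F)(F)F
F6 | step 10 | 8α-iodo malonyl lactone | C=C[C@]1(C)[C@H](OC(=O)OC)[C@H](I)[C@H]2C(C(=O)OC(C)(C)C)C(=O)O[C@H]2[C@H]1C(=C)OS(=O)(=O)C(F)(F)F
F7 | step 6 | 6α-allylic alcohol | C=C[C@]1(C)[C@H](OC(=O)OC)C=C[C@H](O)[C@H]1C(=C)OS(=O)(=O)C(F)(F)F
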